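**Retrosynthetic overview**
1. The target is methyl 6α-acetoxylabda-8(17),12Z,14-trien-19-oate. The plan rests on one feature of the decalin: C5 is the β-carbon of the C4 carboxyl group (C19) and its neighbour C6 carries oxygen. Ring B is therefore cut at C5–C6 into a C6 acyl radical and the C4=C5 bond of a ring A cyclohex-1-enecarboxylate.
2. Ring A comes from 3-methylcyclohexenone: C10 is set by catalytic asymmetric conjugate addition, and the enolate is taken via the triflate to the C4=C5 enoate. The C9(=C11)–C8–C7–C6 chain is grown on a C9 vinyl iodide, and ring B is closed second, by the 6-exo acyl radical cyclisation.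
3. After ring closure the C4–C5 bond is dehydrogenated. Conjugate methylation at C4 and protonation at C5 then set the C4 quaternary centre and the trans fusion from C10. The C6 ketone is reduced to the equatorial 6α-alcohol and acetylated.
4. C9=C11 is hydroborated from the α face and joined to the (Z)-dienyl iodide C12–C16 by Suzuki coupling at C11–C12. The C8 ketal is then hydrolysed and the ketone methylenated (C17) last.

Key step: step 10

Remark: the configuration is read from the SMILES as the normal labdane series (5α-H, 9α-H, 10β-CH3, 4α-CH3/4β-CO2Me, 6α-OAc), and bicyclic compounds are named with labdane numbering (ring A C1–C5/C10, ring B C5–C10, C11 on C9, C19 the ester carbon on C4). In step 1, [Ag(L*)]2 is the silver complex of a chiral N-aryl-N′-(2-sulfonatoaryl)-4,5-diphenylimidazolin-2-ylidene L*, used in the enantiomeric form that gives the S quaternary carbon. Aldehyde 8 is taken as purchased.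

**Step 1**
Reactants: 1 3-methylcyclohex-2-en-1-one; 2 ethynyltrimethylsilane
Product: 5 (S)-3-methyl-3-[1-(trimethylsilyl)ethenyl]cyclohex-1-en-1-yl trifluoromethanesulfonate, via vinylalane 3 (not isolated), via aluminium enolate 4 (not isolated)
Conditions: i-Bu2AlH, hexanes/THF, 55 °C; then 1, Cu(OTf)2 (5 mol %), [Ag(L*)]2 (2.5 mol %), THF, −78 → −15 °C; then MeLi, 0 °C; then PhNTf2, 0 °C → rt
Reagents that add atoms: N-phenylbis(trifluoromethanesulfonimide), O=S(=O)(N(c1ccccc1)S(=O)(=O)C(F)(F)F)C(F)(F)F
Why: Hydroalumination of 2 places Al and Si on the same carbon, and copper–carbene-catalysed enantioselective conjugate addition of this vinylalane to the β-methyl enone is an established route to a vinyl-bearing quaternary carbon, the ligand enantiomer fixing C10 as S; MeLi converts the regiodefined aluminium enolate into an ate complex that PhNTf2 O-triflates, so the enol triflate double bond points toward the new quaternary carbon (conjugate addition/enolate trapping).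

**Step 2**
Reactants: 5 (S)-3-methyl-3-[1-(trimethylsilyl)ethenyl]cyclohex-1-en-1-yl trifluoromethanesulfonate
Product: 6 methyl (S)-3-methyl-3-[1-(trimethylsilyl)ethenyl]cyclohex-1-ene-1-carboxylate
Conditions: Pd(OAc)2 (5 mol %), PPh3, Et3N, CO (1 atm), MeOH/DMF, 40 °C
Reagents that add atoms: carbon monoxide, [C-]#[O+]; methanol, CO
Why: Palladium-catalysed methoxycarbonylation of an enol triflate (oxidative addition, CO insertion, methanolysis) should give the enoate with the double bond fixed at C4=C5, the vinylsilane being inert.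

**Step 3**
Reactants: 6 methyl (S)-3-methyl-3-[1-(trimethylsilyl)ethenyl]cyclohex-1-ene-1-carboxylate
Product: 7 methyl (S)-3-(1-iodoethenyl)-3-methylcyclohex-1-ene-1-carboxylate
Conditions: NIS, (CF3)2CHOH, 0 °C
Reagents that add atoms: N-iodosuccinimide, O=C1CCC(=O)N1I
Why: Ipso-iododesilylation of the 1,1-disubstituted vinylsilane by NIS in an ionising, non-nucleophilic solvent should give the 2-iodoalkene, while the electron-poor enoate does not react with the electrophile.

**Step 4**
Reactants: 7 methyl (S)-3-(1-iodoethenyl)-3-methylcyclohex-1-ene-1-carboxylate; 8 3-[(tert-butyldimethylsilyl)oxy]propanal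
Product: 9 methyl (S)-3-[5-(tert-butyldimethylsilyloxy)-3-hydroxypent-1-en-2-yl]-3-methylcyclohex-1-ene-1-carboxylate (both carbinol epimers)
Conditions: CrCl2 (4 equiv), NiCl2 (2 mol %), DMF, rt
Reagents that add atoms: none
Why: Nozaki–Hiyama–Kishi coupling forms the alkenylchromium species from the hindered vinyl iodide under nickel catalysis and adds it 1,2 to the aldehyde in the presence of the methyl enoate; the new carbinol centre (C8) is formed without control and is removed by oxidation in step 5.

**Step 5**
Reactants: 9 methyl (S)-3-[5-(tert-butyldimethylsilyloxy)-3-hydroxypent-1-en-2-yl]-3-methylcyclohex-1-ene-1-carboxylate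
Product: 10 methyl (S)-3-[5-(tert-butyldimethylsilyloxy)-3-oxopent-1-en-2-yl]-3-methylcyclohex-1-ene-1-carboxylate
Conditions: Dess–Martin periodinane, NaHCO3, CH2Cl2, 0 °C → rt
Reagents that add atoms: none
Why: Dess–Martin oxidation of the allylic alcohol gives the α-methylene ketone under buffered, non-basic conditions that avoid β-elimination of the silyloxy group.

**Step 6**
Reactants: 10 methyl (S)-3-[5-(tert-butyldimethylsilyloxy)-3-oxopent-1-en-2-yl]-3-methylcyclohex-1-ene-1-carboxylate
Product: 11 methyl (S)-3-(1-{2-[2-(tert-butyldimethylsilyloxy)ethyl]-1,3-dioxolan-2-yl}ethenyl)-3-methylcyclohex-1-ene-1-carboxylate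
Conditions: TMSOCH2CH2OTMS (3 equiv), TMSOTf (5 mol %), CH2Cl2, −78 → −20 °C; pyridine quench
Reagents that add atoms: 1,2-bis(trimethylsilyloxy)ethane, C[Si](C)(C)OCCO[Si](C)(C)C
Why: Aprotic, silyl-triflate-catalysed ketalisation with the bis-silyl ether of ethylene glycol converts enones into dioxolanes at low temperature without conjugate addition or double-bond shift, and the C8 ketal both masks the later C8 carbonyl and removes the enone character of C9=C11.

**Step 7**
Reactants: 11 methyl (S)-3-(1-{2-[2-(tert-butyldimethylsilyloxy)ethyl]-1,3-dioxolan-2-yl}ethenyl)-3-methylcyclohex-1-ene-1-carboxylate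
Product: 12 methyl (S)-3-{1-[2-(2-hydroxyethyl)-1,3-dioxolan-2-yl]ethenyl}-3-methylcyclohex-1-ene-1-carboxylate
Conditions: Bu4NF, THF, 0 °C → rt
Reagents that add atoms: none
Why: Fluoride cleavage of the primary silyl ether (desilylation) leaves the ketal, the enoate and the 1,1-disubstituted alkene untouched.

**Step 8**
Reactants: 12 methyl (S)-3-{1-[2-(2-hydroxyethyl)-1,3-dioxolan-2-yl]ethenyl}-3-methylcyclohex-1-ene-1-carboxylate
Product: 13 {2-[1-((S)-3-(methoxycarbonyl)-1-methylcyclohex-2-en-1-yl)ethenyl]-1,3-dioxolan-2-yl}acetic acid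
Conditions: TEMPO (0.2 equiv), PhI(OAc)2 (2.5 equiv), MeCN/H2O, rt
Reagents that add atoms: water, O
Why: TEMPO-catalysed oxidation with PhI(OAc)2 in aqueous acetonitrile takes the primary alcohol through the aldehyde hydrate to the acid under near-neutral conditions that spare the ketal and both alkenes.

**Step 9**
Reactants: 13 {2-[1-((S)-3-(methoxycarbonyl)-1-methylcyclohex-2-en-1-yl)ethenyl]-1,3-dioxolan-2-yl}acetic acid
Product: 14 methyl (S)-3-methyl-3-(1-{2-[2-oxo-2-(phenylselanyl)ethyl]-1,3-dioxolan-2-yl}ethenyl)cyclohex-1-ene-1-carboxylate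
Conditions: PhSeSePh, PBu3, CH2Cl2, 0 °C → rt
Reagents that add atoms: diphenyl diselenide, c1ccc(cc1)[Se][Se]c1ccccc1
Why: Phosphine-mediated selenoesterification (acyloxyphosphonium ion captured by phenylselenolate) gives the acyl selenide under neutral conditions, so the CH2 next to the ketal is never enolised.

**Step 10**
Reactants: 14 methyl (S)-3-methyl-3-(1-{2-[2-oxo-2-(phenylselanyl)ethyl]-1,3-dioxolan-2-yl}ethenyl)cyclohex-1-ene-1-carboxylate
Product: 15 methyl 8,8-ethylenedioxy-6-oxo-12,13,14,15,16,17,18-heptanorlabd-9(11)-en-19-oate (10β-methyl; mixture of C4 and C5 epimers)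
Conditions: Bu3SnH (1.3 equiv) and AIBN (0.2 equiv) by syringe pump, benzene (0.01 M), 80 °C
Reagents that add atoms: none
Why: The tributyltin radical abstracts PhSe from the acyl selenide, the nucleophilic C6 acyl radical adds to C5, the electrophilic β-carbon of the ring A enoate, and the resulting α-ester radical at C4 is reduced by Bu3SnH. The closest known reaction type is the tin-hydride-mediated 6-exo-trig cyclisation of acyl radicals from phenyl selenoesters onto α,β-unsaturated esters. Ring B closes in the 6-exo-trig mode, C6 bonding to C5 with the radical left on the exocyclic C4. The new centres C5 and C4 should form mainly cis-fused (attack on the cyclohexene face reached by the tether at C10, then hydrogen transfer to the freer face), but neither needs control because step 11 returns both carbons to sp2. What the step does need is chemoselectivity: 6-exo attack at C5 is polarity-matched and should beat 7-endo attack at C4, the 4-exo and 5-endo modes at C9=C11 are geometrically disfavoured, loss of CO would give only a primary radical, and slow addition of Bu3SnH at high dilution holds back direct reduction to the aldehyde. The fully substituted C8 and C10 on either side of C9 favour the folded conformer that closes.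

**Step 11**
Reactants: 15 methyl 8,8-ethylenedioxy-6-oxo-12,13,14,15,16,17,18-heptanorlabd-9(11)-en-19-oate
Product: 16 methyl 8,8-ethylenedioxy-6-oxo-12,13,14,15,16,17,18-heptanorlabda-4,9(11)-dien-19-oate
Conditions: IBX (2 equiv), DMSO/fluorobenzene, 65 °C
Reagents that add atoms: none
Why: IBX-mediated ketone dehydrogenation through the enol can only take place across C5–C4, because C8 on the other side carries no hydrogen and the C4–H is activated by the ester, so all C4/C5 isomers of 15 should converge on one ene-keto ester.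

**Step 12**
Reactants: 16 methyl 8,8-ethylenedioxy-6-oxo-12,13,14,15,16,17,18-heptanorlabda-4,9(11)-dien-19-oate
Product: 18 methyl 8,8-ethylenedioxy-6-oxo-12,13,14,15,16,17-hexanorlabd-9(11)-en-19-oate (4α-CH3, 4β-CO2Me, 5α-H, 10β-CH3), via lithium enolate 17 (not isolated)
Conditions: Me2CuLi (from MeLi and CuI), Et2O, −78 → −30 °C; then sat. aq. NH4Cl, −78 °C
Reagents that add atoms: lithium dimethylcuprate, [Li+].C[Cu-]C
Why: Cuprate conjugate addition to this s-cis alkylidene-ketone (as with other 2-alkylidenecycloalkanones) should place methyl on C4, the terminus β to the ketone and the less hindered one, from the α face opposite the pseudo-axial C10 methyl, giving 4α-CH3/4β-CO2Me; the C5 enolate is then protonated from the same open α face to give the trans ring fusion, which is also the more stable one.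

**Step 13**
Reactants: 18 methyl 8,8-ethylenedioxy-6-oxo-12,13,14,15,16,17-hexanorlabd-9(11)-en-19-oate
Product: 19 methyl 8,8-ethylenedioxy-6α-hydroxy-12,13,14,15,16,17-hexanorlabd-9(11)-en-19-oate
Conditions: SmI2 (3 equiv), THF/H2O, 0 °C → rt
Reagents that add atoms: none
Why: Single-electron (ketyl) reduction with SmI2 and water should deliver hydrogen so that the bulky O–Sm group sits equatorial, giving the thermodynamically preferred 6α-alcohol, whereas hydride reagents would attack from the open α face and give the axial 6β-alcohol; the methyl ester is not reduced, and any 6β-alcohol would lactonise onto C19 and be separated.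

**Step 14**
Reactants: 19 methyl 8,8-ethylenedioxy-6α-hydroxy-12,13,14,15,16,17-hexanorlabd-9(11)-en-19-oate
Product: 20 methyl 6α-acetoxy-8,8-ethylenedioxy-12,13,14,15,16,17-hexanorlabd-9(11)-en-19-oate
Conditions: Ac2O, DMAP, pyridine, rt
Reagents that add atoms: acetic anhydride, CC(=O)OC(C)=O
Why: DMAP-catalysed acetylation of the equatorial secondary alcohol; C4 is already quaternary with its ester on the opposite (β) face, so neither lactonisation nor enolate chemistry interferes and the acetate can be carried to the end.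

**Step 15**
Reactants: 21 prop-2-yn-1-ol
Product: 23 (Z)-3-iodo-2-methylprop-2-en-1-ol, via alkenylmagnesium chelate 22 (not isolated)
Conditions: MeMgBr (3 equiv), CuI (10 mol %), THF, −10 °C → rt; then I2, −78 → 0 °C
Reagents that add atoms: methylmagnesium bromide, C[Mg]Br; iodine, II
Why: Copper-catalysed anti-carbomagnesiation of the propargylic alkoxide places methyl on the internal carbon and magnesium on the terminal carbon within a five-membered chelate, and iodinolysis with retention gives the Z iodoalkene (iodine cis to CH2OH).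

**Step 16**
Reactants: 23 (Z)-3-iodo-2-methylprop-2-en-1-ol
Product: 24 (Z)-3-iodo-2-methylprop-2-enal
Conditions: MnO2, CH2Cl2, rt, dark
Reagents that add atoms: none
Why: MnO2 oxidation of the allylic alcohol is neutral and should keep the Z geometry of the iodoenal.

**Step 17**
Reactants: 24 (Z)-3-iodo-2-methylprop-2-enal
Product: 25 (Z)-1-iodo-2-methylbuta-1,3-diene (volatile; kept as a solution)
Conditions: Ph3PCH3Br, n-BuLi, THF, −78 → 0 °C
Reagents that add atoms: methyltriphenylphosphonium bromide, C[P+](c1ccccc1)(c1ccccc1)c1ccccc1.[Br-]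
Why: Wittig methylenation of the enal with the non-stabilised ylide at low temperature forms the terminal vinyl group without touching the C–I bond or the Z double bond.

**Step 18**
Reactants: 20 methyl 6α-acetoxy-8,8-ethylenedioxy-12,13,14,15,16,17-hexanorlabd-9(11)-en-19-oate; 25 (Z)-1-iodo-2-methylbuta-1,3-diene
Product: 27 methyl 6α-acetoxy-8,8-ethylenedioxy-17-norlabda-12Z,14-dien-19-oate, via alkylborane 26 (not isolated)
Conditions: 9-BBN, THF, 60 °C; H2O; then 25, Pd(dppf)Cl2 (10 mol %), AsPh3, Cs2CO3, DMF/THF/H2O, rt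
Reagents that add atoms: none
Why: 9-BBN hydroboration puts boron on C11 and hydrogen on C9 from the α face, because the β face is screened by the axial C10 methyl and the axial ketal oxygen on C8, which sets C9 with the side chain equatorial (β); B-alkyl Suzuki–Miyaura coupling of the primary alkylborane with the Z vinyl iodide then forms C11–C12 with retention of alkene geometry under conditions mild enough for the acetate.

**Step 19**
Reactants: 27 methyl 6α-acetoxy-8,8-ethylenedioxy-17-norlabda-12Z,14-dien-19-oate
Product: 28 methyl 6α-acetoxy-8-oxo-17-norlabda-12Z,14-dien-19-oate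
Conditions: p-TsOH·H2O (cat.), acetone/H2O, rt
Reagents that add atoms: water, O
Why: Acid-catalysed ketal hydrolysis frees the C8 ketone; the equatorial acetate is poorly aligned for β-elimination, C9 stays in its stable equatorial configuration, and dilute acid at room temperature should leave the diene intact.

**Step 20**
Reactants: 28 methyl 6α-acetoxy-8-oxo-17-norlabda-12Z,14-dien-19-oate
Product: 29 methyl 6α-acetoxylabda-8(17),12Z,14-trien-19-oate (target)
Conditions: Zn, CH2Br2, TiCl4 (pre-formed reagent), THF/CH2Cl2, 0 °C → rt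
Reagents that add atoms: dibromomethane, BrCBr
Why: Takai–Lombardo methylenation is non-basic, so the hindered, enolisable C8 ketone should be converted into the exocyclic alkene without epimerising C9, eliminating the β-acetoxy group or attacking the ester and acetate carbonyls.

**Compound list**
1 | 3-methylcyclohex-2-en-1-one | CC1=CC(=O)CCC1 | starting material
2 | ethynyltrimethylsilane | C#C[Si](C)(C)C | starting material
3 | diisobutyl[1-(trimethylsilyl)ethenyl]alane | C=C([Si](C)(C)C)[Al](CC(C)C)CC(C)C | intermediate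
4 | diisobutylaluminium (S)-3-methyl-3-[1-(trimethylsilyl)ethenyl]cyclohex-1-en-1-olate | CC(C)C[Al](CC(C)C)OC1=C[C@@](C)(C(=C)[Si](C)(C)C)CCC1 | intermediate
5 | (S)-3-methyl-3-[1-(trimethylsilyl)ethenyl]cyclohex-1-en-1-yl trifluoromethanesulfonate | O=S(=O)(OC1=C[C@@](C)(C(=C)[Si](C)(C)C)CCC1)C(F)(F)F | intermediate
6 | methyl (S)-3-methyl-3-[1-(trimethylsilyl)ethenyl]cyclohex-1-ene-1-carboxylate | COC(=O)C1=C[C@@](C)(C(=C)[Si](C)(C)C)CCC1 | intermediate
7 | methyl (S)-3-(1-iodoethenyl)-3-methylcyclohex-1-ene-1-carboxylate | COC(=O)C1=C[C@@](C)(C(=C)I)CCC1 | intermediate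
8 | 3-[(tert-butyldimethylsilyl)oxy]propanal | O=CCCO[Si](C)(C)C(C)(C)C | starting material
9 | methyl (S)-3-[5-(tert-butyldimethylsilyloxy)-3-hydroxypent-1-en-2-yl]-3-methylcyclohex-1-ene-1-carboxylate (carbinol epimers) | COC(=O)C1=C[C@@](C)(C(=C)C(O)CCO[Si](C)(C)C(C)(C)C)CCC1 | intermediate
10 | methyl (S)-3-[5-(tert-butyldimethylsilyloxy)-3-oxopent-1-en-2-yl]-3-methylcyclohex-1-ene-1-carboxylate | COC(=O)C1=C[C@@](C)(C(=C)C(=O)CCO[Si](C)(C)C(C)(C)C)CCC1 | intermediate
11 | methyl (S)-3-(1-{2-[2-(tert-butyldimethylsilyloxy)ethyl]-1,3-dioxolan-2-yl}ethenyl)-3-methylcyclohex-1-ene-1-carboxylate | COC(=O)C1=C[C@@](C)(C(=C)C2(CCO[Si](C)(C)C(C)(C)C)OCCO2)CCC1 | intermediate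
12 | methyl (S)-3-{1-[2-(2-hydroxyethyl)-1,3-dioxolan-2-yl]ethenyl}-3-methylcyclohex-1-ene-1-carboxylate | COC(=O)C1=C[C@@](C)(C(=C)C2(CCO)OCCO2)CCC1 | intermediate
13 | {2-[1-((S)-3-(methoxycarbonyl)-1-methylcyclohex-2-en-1-yl)ethenyl]-1,3-dioxolan-2-yl}acetic acid | COC(=O)C1=C[C@@](C)(C(=C)C2(CC(=O)O)OCCO2)CCC1 | intermediate
14 | methyl (S)-3-methyl-3-(1-{2-[2-oxo-2-(phenylselanyl)ethyl]-1,3-dioxolan-2-yl}ethenyl)cyclohex-1-ene-1-carboxylate | COC(=O)C1=C[C@@](C)(C(=C)C2(CC(=O)[Se]c3ccccc3)OCCO2)CCC1 | intermediate
15 | methyl 8,8-ethylenedioxy-6-oxo-12,13,14,15,16,17,18-heptanorlabd-9(11)-en-19-oate (10β-methyl; C4 and C5 epimers) | C=C1C2(OCCO2)CC(=O)C3[C@]1(C)CCCC3C(=O)OC | intermediate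
16 | methyl 8,8-ethylenedioxy-6-oxo-12,13,14,15,16,17,18-heptanorlabda-4,9(11)-dien-19-oate | C=C1C2(OCCO2)CC(=O)C3=C(C(=O)OC)CCC[C@@]31C | intermediate
17 | lithium C5=C6 enolate of 18 | C=C1C2(OCCO2)CC(O[Li])=C3[C@]1(C)CCC[C@]3(C)C(=O)OC | intermediate
18 | methyl 8,8-ethylenedioxy-6-oxo-12,13,14,15,16,17-hexanorlabd-9(11)-en-19-oate (4α-CH3, 5α-H) | C=C1C2(OCCO2)CC(=O)[C@@H]3[C@]1(C)CCC[C@]3(C)C(=O)OC | intermediate
19 | methyl 8,8-ethylenedioxy-6α-hydroxy-12,13,14,15,16,17-hexanorlabd-9(11)-en-19-oate | C=C1C2(OCCO2)C[C@H](O)[C@@H]3[C@]1(C)CCC[C@]3(C)C(=O)OC | intermediate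
20 | methyl 6α-acetoxy-8,8-ethylenedioxy-12,13,14,15,16,17-hexanorlabd-9(11)-en-19-oate | C=C1C2(OCCO2)C[C@H](OC(C)=O)[C@@H]3[C@]1(C)CCC[C@]3(C)C(=O)OC | intermediate
21 | prop-2-yn-1-ol | C#CCO | starting material
22 | bromomagnesium (Z)-3-(bromomagnesio)-2-methylprop-2-en-1-olate | Br[Mg]/C=C(/C)CO[Mg]Br | intermediate
23 | (Z)-3-iodo-2-methylprop-2-en-1-ol | OC/C(C)=C\I | intermediate
24 | (Z)-3-iodo-2-methylprop-2-enal | O=C/C(C)=C\I | intermediate
25 | (Z)-1-iodo-2-methylbuta-1,3-diene | C=C/C(C)=C\I | intermediate
26 | methyl 6α-acetoxy-11-(9-borabicyclo[3.3.1]nonan-9-yl)-8,8-ethylenedioxy-12,13,14,15,16,17-hexanorlabdan-19-oate (9α-H) | C1CC2CCCC(C1)B2C[C@H]3C4(OCCO4)C[C@H](OC(C)=O)[C@@H]5[C@]3(C)CCC[C@]5(C)C(=O)OC | intermediate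
27 | methyl 6α-acetoxy-8,8-ethylenedioxy-17-norlabda-12Z,14-dien-19-oate | C=C/C(C)=C\C[C@H]1C2(OCCO2)C[C@H](OC(C)=O)[C@@H]3[C@]1(C)CCC[C@]3(C)C(=O)OC | intermediate
28 | methyl 6α-acetoxy-8-oxo-17-norlabda-12Z,14-dien-19-oate | C=C/C(C)=C\C[C@H]1C(=O)C[C@H](OC(C)=O)[C@@H]2[C@]1(C)CCC[C@]2(C)C(=O)OC | intermediate
29 | methyl 6α-acetoxylabda-8(17),12Z,14-trien-19-oate | C=C/C(C)=C\C[C@H]1C(=C)C[C@H](OC(C)=O)[C@@H]2[C@]1(C)CCC[C@]2(C)C(=O)OC | target

**Step count and risks**
Total step count: 20. Longest linear sequence: 17 (steps 1–14 and 18–20; steps 15–17 make the dienyl iodide).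

Steps most likely to fail:

Step 10. Hydrogen transfer to the acyl radical, or loss of CO, may outrun closure onto C5, which sits next to the quaternary C10. The fallback sets out from alcohol 12. Dess–Martin oxidation would give the aldehyde methyl (S)-3-methyl-3-{1-[2-(2-oxoethyl)-1,3-dioxolan-2-yl]ethenyl}cyclohex-1-ene-1-carboxylate F1. An intramolecular Stetter reaction (triazolium carbene precatalyst, i-Pr2NEt, toluene) would then add the acyl anion equivalent at C6 to C5 of the enoate in a polar 6-exo closure. The route is rejoined at keto ester 15.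

Step 11. Enolisation may run mainly toward C7, where no dehydrogenation is possible, while the hindered C5 enol forms slowly; prolonged heating may over-oxidise ring A. The fallback sets out from 15. Soft enolisation (TMSOTf, Et3N, CH2Cl2) would give the C5=C6 silyl enol ether methyl 8,8-ethylenedioxy-6-(trimethylsilyloxy)-12,13,14,15,16,17,18-heptanorlabda-5,9(11)-dien-19-oate F2. Saegusa–Ito oxidation with Pd(OAc)2 in MeCN would then remove the C4 hydrogen by β-hydride elimination and return the route to 16; any C6=C7 enol ether is hydrolysed back to 15 and recycled.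

Step 13. Hydrogen delivery at C6 may show poor facial selectivity, giving the axial 6β-alcohol, which is lost as the C19 lactone. The fallback sets out from 18. SN2 demethylation of the hindered ester (n-PrSLi, HMPA) would give 8,8-ethylenedioxy-6-oxo-12,13,14,15,16,17-hexanorlabd-9(11)-en-19-oic acid F3. Its lithium carboxylate would be reduced with lithium in liquid ammonia (t-BuOH, −78 °C), the classical thermodynamic reduction to the equatorial alcohol, giving 8,8-ethylenedioxy-6α-hydroxy-12,13,14,15,16,17-hexanorlabd-9(11)-en-19-oic acid F4. Esterification with TMSCHN2 in MeOH/toluene returns the route to 19.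

**Further compounds**
F1 | step 10 | methyl (S)-3-methyl-3-{1-[2-(2-oxoethyl)-1,3-dioxolan-2-yl]ethenyl}cyclohex-1-ene-1-carboxylate | COC(=O)C1=C[C@@](C)(C(=C)C2(CC=O)OCCO2)CCC1
F2 | step 11 | methyl 8,8-ethylenedioxy-6-(trimethylsilyloxy)-12,13,14,15,16,17,18-heptanorlabda-5,9(11)-dien-19-oate (C4 epimers) | C=C1C2(OCCO2)CC(O[Si](C)(C)C)=C3[C@]1(C)CCCC3C(=O)OC
F3 | step 13 | 8,8-ethylenedioxy-6-oxo-12,13,14,15,16,17-hexanorlabd-9(11)-en-19-oic acid | C=C1C2(OCCO2)CC(=O)[C@@H]3[C@]1(C)CCC[C@]3(C)C(=O)O
F4 | step 13 | 8,8-ethylenedioxy-6α-hydroxy-12,13,14,15,16,17-hexanorlabd-9(11)-en-19-oic acid | C=C1C2(OCCO2)C[C@H](O)[C@@H]3[C@]1(C)CCC[C@]3(C)C(=O)O
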